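**Strategy.** Ring B, the 2,3-dihydro-4H-pyran-4-one (O1, C2, C3, C4, C4a, C8a), is disconnected at C2–C3. The key step is a diastereoselective intramolecular rhodium carbenoid C–H insertion. The carbenoid carbon, the future C3 next to the C4 ketone, inserts into a C–H bond of the O–CH2 group of a plain n-octyl ether, so ring B is closed and the C2 stereocentre is created in one operation. It exploits that C2 is an ether carbon on O1, held 1,6 to C3 across the rigid C4a=C8a enol ether double bond of lactone ring A. The precursor is a 4-diazoacetyl-3-octyloxy-5,6-dihydropyran-2-one, assembled from (R)-1,2-epoxydodecane, tert-butyl acetate, an oxalyl unit and 1-octanol.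

Key step: step 6

Remark (numbering): the target is numbered as a pyrano[3,4-b]pyran: O1, C2 (heptyl, S), C3, C4 (ketone), C4a, C5, C6 (decyl, R), O7, C8 (lactone C=O), C8a. Ring A is the lactone, ring B the dihydropyranone. The monocyclic intermediates carry ordinary pyran-2-one numbering.

Assumption: the sense of induction of the chiral rhodium carboxylate cannot be assigned in advance for this substrate. Both antipodes of the catalyst are available, and the one that delivers (2S) is to be used.

**Step 1**
Reactants: 1 tert-butyl acetate; 2 (R)-1,2-epoxydodecane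
Product: 3 tert-butyl (4R)-4-hydroxytetradecanoate
Conditions: LiN(iPr)2, THF, −78 °C; Et2AlCl; then 2, −78 °C to rt; aq. HCl work-up
Reagents that add atoms: none
Why: The diethylaluminium enolate of the ester should open the terminal epoxide by SN2 attack at the unsubstituted carbon (epoxide opening by an aluminium ester enolate), so the carbinol centre of 2 is carried unchanged into 3 as the future C6 (R).

**Step 2**
Reactants: 3 tert-butyl (4R)-4-hydroxytetradecanoate; 4 ethyl chlorooxoacetate
Product: 5 tert-butyl (4R)-4-[(2-ethoxy-2-oxoacetyl)oxy]tetradecanoate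
Conditions: pyridine, DMAP (cat.), CH2Cl2, 0 °C
Reagents that add atoms: none
Why: O-acylation of the secondary alcohol by the acid chloride should give the mixed oxalate without touching the stereocentre.

**Step 3**
Reactants: 5 tert-butyl (4R)-4-[(2-ethoxy-2-oxoacetyl)oxy]tetradecanoate
Product: 6 tert-butyl (6R)-6-decyl-3-hydroxy-2-oxo-5,6-dihydro-2H-pyran-4-carboxylate
Conditions: KOtBu (1.5 equiv), THF, 0 °C to rt, high dilution; then aq. HCl
Reagents that add atoms: none
Why: Dieckmann-type intramolecular Claisen condensation of the only enolisable position (alpha to the tert-butyl ester) onto the oxalate should end in the six-membered alpha-keto lactone, whose stabilised enolate is the thermodynamic sink; no stereocentre is formed and 6 is expected as the enol.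

**Step 4**
Reactants: 6 tert-butyl (6R)-6-decyl-3-hydroxy-2-oxo-5,6-dihydro-2H-pyran-4-carboxylate; 7 1-octanol
Product: 8 tert-butyl (6R)-6-decyl-3-(octyloxy)-2-oxo-5,6-dihydro-2H-pyran-4-carboxylate
Conditions: PPh3, DIAD, THF, 0 °C to rt
Reagents that add atoms: none
Why: Mitsunobu alkylation of the acidic enol should go on oxygen, because C4 is already fully substituted and the tert-butyl ester offers no second enol oxygen.

**Step 5**
Reactants: 8 tert-butyl (6R)-6-decyl-3-(octyloxy)-2-oxo-5,6-dihydro-2H-pyran-4-carboxylate
Product: 10 (6R)-6-decyl-4-(2-diazoacetyl)-3-(octyloxy)-5,6-dihydro-2H-pyran-2-one, via acid chloride 9 (not isolated)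
Conditions: SOCl2, H2O (1 equiv), rt; evaporate; then CH2N2 (excess), Et2O, 0 °C
Reagents that add atoms: diazomethane C=[N+]=[N-]; thionyl chloride ClS(Cl)=O (chlorine of intermediate 9 only)
Why: Chlorinative cleavage of the tert-butyl ester by thionyl chloride should give the acid chloride directly with the lactone intact, and acylation of diazomethane (first stage of the Arndt–Eistert sequence) should then give the diazoketone, the hindered and donor-substituted C=C bond being a poor dipolarophile.

**Step 6**
Reactants: 10 (6R)-6-decyl-4-(2-diazoacetyl)-3-(octyloxy)-5,6-dihydro-2H-pyran-2-one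
Product: 11 (2S,6R)-6-decyl-2-heptyl-2,3,5,6-tetrahydropyrano[3,4-b]pyran-4,8-dione
Conditions: Rh2(S-PTTL)4 [dirhodium tetrakis(N-phthaloyl-(S)-tert-leucinate)] (1 mol %), CH2Cl2, slow addition of 10, 0 °C to rt
Reagents that add atoms: none
Why: Loss of N2 from 10 at the divalent rhodium carboxylate should give an electrophilic rhodium carbenoid at the future C3, which inserts through a concerted three-centre transition state into a C–H bond of the O–CH2 group of the octyl ether (intramolecular carbenoid C–H insertion; the closest known case is the formation of chroman-4-ones from 2-alkoxyaryl diazoketones). Ring B closes through a six-membered (1,6) insertion transition state, the only productive ring size because the 1,5 position is O1 itself and the cis geometry at C4a=C8a holds the carbenoid next to the ether. The C2 stereocentre is set by the chiral carboxylate ligand sphere, which differentiates the two diastereotopic hydrogens of the O–CH2 group, while C6 is too remote to interfere and stays untouched. The step needs C–H insertion to win over oxonium ylide formation at O1; this is favoured by the low basicity of O1, whose lone pair is delocalised into both carbonyl groups, and by the absence of a readily migrating group on it, so reversible ylide formation should be unproductive. Since C6 is already fixed as R, any minor C2 epimer is a diastereomer and should be removable by chromatography; neutral conditions avoid epimerisation of C2 by retro-oxa-Michael opening.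

**Compound list**
1 | tert-butyl acetate | CC(=O)OC(C)(C)C | starting material
2 | (R)-1,2-epoxydodecane | CCCCCCCCCC[C@@H]1CO1 | starting material
3 | tert-butyl (4R)-4-hydroxytetradecanoate | CCCCCCCCCC[C@@H](O)CCC(=O)OC(C)(C)C | intermediate
4 | ethyl chlorooxoacetate | CCOC(=O)C(=O)Cl | starting material
5 | tert-butyl (4R)-4-[(2-ethoxy-2-oxoacetyl)oxy]tetradecanoate | CCCCCCCCCC[C@@H](OC(=O)C(=O)OCC)CCC(=O)OC(C)(C)C | intermediate
6 | tert-butyl (6R)-6-decyl-3-hydroxy-2-oxo-5,6-dihydro-2H-pyran-4-carboxylate | CCCCCCCCCC[C@@H]1CC(C(=O)OC(C)(C)C)=C(O)C(=O)O1 | intermediate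
7 | 1-octanol | CCCCCCCCO | starting material
8 | tert-butyl (6R)-6-decyl-3-(octyloxy)-2-oxo-5,6-dihydro-2H-pyran-4-carboxylate | CCCCCCCCCC[C@@H]1CC(C(=O)OC(C)(C)C)=C(OCCCCCCCC)C(=O)O1 | intermediate
9 | (6R)-6-decyl-3-(octyloxy)-2-oxo-5,6-dihydro-2H-pyran-4-carbonyl chloride | CCCCCCCCCC[C@@H]1CC(C(Cl)=O)=C(OCCCCCCCC)C(=O)O1 | intermediate
10 | (6R)-6-decyl-4-(2-diazoacetyl)-3-(octyloxy)-5,6-dihydro-2H-pyran-2-one | CCCCCCCCCC[C@@H]1CC(C(=O)C=[N+]=[N-])=C(OCCCCCCCC)C(=O)O1 | intermediate
11 | (2S,6R)-6-decyl-2-heptyl-2,3,5,6-tetrahydropyrano[3,4-b]pyran-4,8-dione | CCCCCCCCCC[C@@H]1CC2=C(O[C@@H](CCCCCCC)CC2=O)C(=O)O1 | target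

**Totals**
Total step count: 6. Longest linear sequence: 6 steps (1 and 2 to 11).

**Steps most likely to fail**

Step 6. The carbenoid may be diverted, by attack of O1 to an oxonium ylide that fragments or by dimerisation, or the catalyst may discriminate the two O–CH2 hydrogens poorly. The fallback makes C2–C3 by an aldol reaction and closes ring B through oxygen. It sets out from acid chloride 9, generated from 8 as in step 5. Coupling with MeMgBr under Fe(acac)3 catalysis (THF, −78 °C) should give the methyl ketone (6R)-4-acetyl-6-decyl-3-(octyloxy)-5,6-dihydro-2H-pyran-2-one F1. Its boron enolate (the antipode of Ipc2BCl that directs attack on the Re face of octanal, Et3N, CH2Cl2, −78 °C) should add to octanal to give the beta-hydroxy ketone (6R)-6-decyl-4-[(3S)-3-hydroxydecanoyl]-3-(octyloxy)-5,6-dihydro-2H-pyran-2-one F2. Catalytic TFA in CH2Cl2 should then bring about conjugate addition of the hydroxyl group to C3 of the lactone and loss of 1-octanol (vinylogous transesterification). This comes back to the route at target 11.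

Step 5. Cleavage of the tert-butyl ester by thionyl chloride may stall, the hydrogen chloride formed may add to the diazoketone, or diazomethane may add across the C=C bond of the acid chloride. The fallback sets out from 8 and avoids the acid chloride. TFA in CH2Cl2 should give the acid (6R)-6-decyl-3-(octyloxy)-2-oxo-5,6-dihydro-2H-pyran-4-carboxylic acid F3. Isobutyl chloroformate and N-methylmorpholine (THF, −15 °C) should convert it into the mixed carbonic anhydride (6R)-6-decyl-3-(octyloxy)-2-oxo-5,6-dihydro-2H-pyran-4-carboxylic isobutyl carbonic anhydride F4. Diazomethane then acylates on the acyl carbonyl, and the route is rejoined at 10.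

Step 3. Acyl transfer may stop at the open-chain stage, the liberated alkoxide may close onto the tert-butyl ester to a gamma-lactone, or intermolecular Claisen condensation may compete. The fallback sets out from 3 and separates C-acylation from lactonisation. TBSCl and imidazole (DMF) should give the silyl ether tert-butyl (4R)-4-[(tert-butyldimethylsilyl)oxy]tetradecanoate F5. Its lithium enolate (LiN(iPr)2, THF, −78 °C) with diethyl oxalate should give, by crossed Claisen condensation, the oxalyl ester 4-tert-butyl 1-ethyl 3-[(2R)-2-[(tert-butyldimethylsilyl)oxy]dodecyl]-2-oxobutanedioate F6. HF·pyridine in THF should remove the silyl group, and the free hydroxyl should lactonise onto the activated ethyl ester. This comes back to the route at 6.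

**Further compounds**
F1 | step 6 | (6R)-4-acetyl-6-decyl-3-(octyloxy)-5,6-dihydro-2H-pyran-2-one | CCCCCCCCCC[C@@H]1CC(C(C)=O)=C(OCCCCCCCC)C(=O)O1
F2 | step 6 | (6R)-6-decyl-4-[(3S)-3-hydroxydecanoyl]-3-(octyloxy)-5,6-dihydro-2H-pyran-2-one | CCCCCCCCCC[C@@H]1CC(C(=O)C[C@@H](O)CCCCCCC)=C(OCCCCCCCC)C(=O)O1
F3 | step 5 | (6R)-6-decyl-3-(octyloxy)-2-oxo-5,6-dihydro-2H-pyran-4-carboxylic acid | CCCCCCCCCC[C@@H]1CC(C(=O)O)=C(OCCCCCCCC)C(=O)O1
F4 | step 5 | (6R)-6-decyl-3-(octyloxy)-2-oxo-5,6-dihydro-2H-pyran-4-carboxylic isobutyl carbonic anhydride | CCCCCCCCCC[C@@H]1CC(C(=O)OC(=O)OCC(C)C)=C(OCCCCCCCC)C(=O)O1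
F5 | step 3 | tert-butyl (4R)-4-[(tert-butyldimethylsilyl)oxy]tetradecanoate | CCCCCCCCCC[C@@H](O[Si](C)(C)C(C)(C)C)CCC(=O)OC(C)(C)C
F6 | step 3 | 4-tert-butyl 1-ethyl 3-[(2R)-2-[(tert-butyldimethylsilyl)oxy]dodecyl]-2-oxobutanedioate | CCCCCCCCCC[C@@H](O[Si](C)(C)C(C)(C)C)CC(C(=O)OC(C)(C)C)C(=O)C(=O)OCC
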